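## Analysis of the target

The molecule consists of two chromans that share the tetrasubstituted benzene ring D. Chroman 1 (ring A fused to pyran ring C with O1, C2, C3, C4) carries ring D on C4 through D1 and the 2-hydroxy-4,5-dimethoxyphenyl ring B on C3. Chroman 2 (ring A′ with O1′, C2′, C3′, C4′) is attached to D6 through C3′, while D2 bears a methoxy and D4 a hydroxy group. There are three stereocentres: C3 (R) and C4 (S) are neighbours and trans on ring C, and C3′ (R) lies beyond ring D, too far away to exert or receive induction, so the C3/C4 pair and C3′ each need their own controlling element. C4 is a doubly benzylic methine whose ring D substituent is flanked on both sides (D2 methoxy, D6 chromanyl); every bond formation at C4 is therefore crowded, and carbinol or cationic forms of C4 ionise very easily. Four phenols (C7, C7′, D4, B2) stand beside three methyl ethers (D2, B4, B5) on equally electron-rich rings, so no late demethylation can be selective: each methyl ether must be placed deliberately and the phenols carried as benzyl ethers that fall in one neutral hydrogenolysis. Ring D adds a regiochemical problem, a 1,2,3,5-pattern with two different oxygens. The plan rests on ring B: its hydroxyl on B2 is ortho to B1, the carbon bonded to C3, and para to the methoxy on B5; a second methoxy sits on B4, and B3 and B6 are unsubstituted. This is the pattern that a chromium carbene benzannulation writes onto a terminal alkyne.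

## Retrosynthetic reasoning

**36 to 35.** The last operation frees the phenols on C7, D4 and C7′ by hydrogenolysis of 35. The skeleton contains no benzylic C–O bond, so nothing else is cleaved and the finished polyphenol never meets acid, base or oxidant.

**35 to 28 and 33 (key disconnection).** Ring B is taken apart completely by cutting B1–B2, B2–B3 and B5–B6. B1 and B6 become the two carbons of the ethynyl group of 28, B2 with its oxygen becomes a carbonyl ligand, and B5, B4 and B3 become the carbene carbon and the methoxyvinyl group of 33. The cut is made here because it shrinks the substituent next to the congested C4 from an ortho-oxygenated aryl group to the slimmest carbon group available, so the C3–C4 bond can be made before ring B exists. It also delivers the B2 hydroxyl free while the other three phenols stay benzylated. The forward reaction must insert the alkyne with its chromanyl-bearing carbon next to the carbonyl-derived carbon and must leave C3, C4 and C3′ untouched.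

**33 to 29 and 30.** The carbene complex is cut at the bond between the carbene carbon and the vinyl group and at the O–methyl bond. Metalated 29 (31) adds to a carbonyl ligand of 30, and the acylmetalate 32 is methylated on oxygen.

**28 to 27, 26 and 25.** The ethynyl group is traced back through one-carbon homologation of aldehyde 27 to alcohol 26 and its silyl ether 25. An alkynyl group is deliberately not carried through the ring-forming step: a β,γ-alkynyl aldehyde isomerises to the allenyl aldehyde under amine catalysis, whereas a silyloxymethyl group is inert and costs only two routine extra steps.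

**25 to 24, then 21 and 22.** In 25 the bonds C3–C4 and O1–C2 are cut. Forward, carbinol 21 is dehydrated to the ortho-quinone methide 23. The enamine of 22 adds to the methide carbon and the phenol oxygen closes onto the former carbonyl carbon to give lactol 24, which is deoxygenated. This disconnection forms both stereocentres of ring C in one catalyst-controlled event, independent of C3′, and keeps the nucleophile small where crowding is worst.

**21 to 18 and 1.** The C4–D1 bond is cut between aryllithium 19 (from bromide 18) and aldehyde 1, used as its phenoxide 20. Cutting here, and not at C4–C4a, lets the same purchased aldehyde 1 serve ring A and ring A′, and the bromine atom of 18 marks D1 unambiguously.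

**18 to 17, 16, 15, then 13 and 4.** Chroman 2 is opened at O1′–C2′ (phenol displacing an activated primary alcohol) and at C3′–C4′ (alkylation of enolate 14 with benzylic bromide 4). The oxazolidinone auxiliary of 13 fixes C3′ by reagent control.

**4 to 3, 2 and 1.** The bromide comes from 1 by protection, reduction and bromination.

**13 to 11, 10, 8, 7, 6 and 5.** Ring D gets its pattern from symmetric 5. One phenol is benzylated (future D4) and the other acetylated (future D2), so that bromination goes para to the benzyloxy group, to D1. The acetate is then exchanged for the methyl ether, which settles D2 methoxy against D4 benzyloxy.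

## Alternatives that were turned down

**Alternative 1:** Ring D is completed by an aryne acyl-alkylation that cuts D1–C4 and D6–C3′ together.
- Forward step: fluoride releases the alkoxy-aryne from silyl triflate A1. The enolate carbon of the ring A β-keto ester A2 adds to D6, the aryl anion at D1 closes onto the ketone, and the four-membered alkoxide fragments to A3. A3 is ring D carrying the ring A aroyl group on D1 and an acetate arm on D6.
- For: one step joins ring A to ring D and places both carbon substituents of ring D with regiochemistry dictated by the alkoxy group of the aryne. On this point it is stronger than the chosen route, which spends steps 4 to 7 on the same pattern.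
- Against: the step closes no ring of the target and sets no stereocentre. C4 arrives as a ketone ringed by three ortho substituents, and converting it into the C4 methine with C3 attached trans is the most crowded transformation the target offers. A1 needs the same D2/D4 differentiation plus an ortho-silyl triflate, and chroman 2 would have to be grown from the acetate arm beside an electrophilic ketone.
- Comparison: the chosen strategy creates C4 as an sp3 centre together with C3 in one step and leaves only ring B for the end. After A3, rings C and B, chroman 2 and all three stereocentres are still open.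

**Alternative 2:** C3–C4 and O1–C2 are cut with ring B already on the two-carbon partner.
- Forward step: methide 23, released from carbinol 21, is attacked at C4 by the chiral ammonium or azolium enolate generated from the activated ring B arylacetate A4. The phenoxide then acylates, closing lactone A5 with C3 and C4 set. Lactone reduction, Mitsunobu closure and hydrogenolysis would finish.
- For: it is the most convergent plan, all carbons are in place after the key step, no stoichiometric metal is needed, and the route would be about six steps shorter. On step economy it is clearly stronger.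
- Against: the new C3–C4 bond would join a carbon bearing the ortho-benzyloxy ring B to a methide carbon bearing the doubly ortho-substituted ring D. That is the most hindered version of the most hindered bond, made with an enolate less nucleophilic than an aldehyde enamine. The lactone must then be reduced at an acidic α-aryl centre.
- Comparison: the chosen strategy uses the same methide 23 but with a small aliphatic enamine, and builds ring B only once the congested bond exists. It pays for this with extra steps and one equivalent of chromium.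

**Alternative 3:** Ring D is made by cycloaddition, cutting D1–D2 and D5–D6.
- Forward step: diene A7 adds to ynone A6, whose triple bond lies between the future C4 carbonyl and C3′ of a finished chroman 2. Loss of one alkoxy group and of the silyl group aromatises the adduct to benzophenone A8, with methoxy on D2 and a free hydroxyl on D4.
- For: the polarity of diene and ynone solves both the regiochemistry of ring D and the D2/D4 differentiation in one step. This is better than the statistical monobenzylation used here.
- Against: the propargylic C3′–H of A6 is γ to the ynone carbonyl, and isomerisation to the allenyl ketone would racemise C3′ under the heat or Lewis acid the cycloaddition needs. An enantiopure 3-alkynylchroman is itself not trivial to make. A8 is again a crowded diaryl ketone, so the C4 problem of Alternative 1 returns, with ring C, ring B and the C3/C4 pair still to come.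
- Comparison: the chosen route sets C3′ by auxiliary control on a centre that is never made acidic afterwards, and sets C3/C4 together.

Key step: step 21

Remark: ArD stands for the 4-(benzyloxy)-2-[(3R)-7-(benzyloxy)chroman-3-yl]-6-methoxyphenyl group (ring D with chroman 2 attached). Compounds 1 and 22 are taken as purchasable. In the SMILES of 34 the η6-bound Cr(CO)3 unit is written as a separate component.

## Route

Step 1
Reactants: 1 4-(benzyloxy)-2-hydroxybenzaldehyde
Product: 2 4-(benzyloxy)-2-(methoxymethoxy)benzaldehyde
Conditions: MOMCl, iPr2NEt, CH2Cl2, 0 °C to rt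
Reagents that add atoms: chloromethyl methyl ether, COCCl
Why: O-alkylation of the phenol to its methoxymethyl acetal; the acetal survives hydride, enolate and Mitsunobu chemistry and is later removed by acid without touching benzyl ethers.

Step 2
Reactants: 2 4-(benzyloxy)-2-(methoxymethoxy)benzaldehyde
Product: 3 [4-(benzyloxy)-2-(methoxymethoxy)phenyl]methanol
Conditions: NaBH4, MeOH, 0 °C
Reagents that add atoms: none
Why: Hydride reduction of the aldehyde; nothing else in 2 is reducible by NaBH4.

Step 3
Reactants: 3 [4-(benzyloxy)-2-(methoxymethoxy)phenyl]methanol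
Product: 4 4-(benzyloxy)-1-(bromomethyl)-2-(methoxymethoxy)benzene
Conditions: CBr4, PPh3, CH2Cl2, 0 °C; used at once
Reagents that add atoms: carbon tetrabromide, BrC(Br)(Br)Br
Why: Appel reaction under neutral conditions that keep the acetal; the electron-rich benzylic bromide ionises easily and is therefore not stored.

Step 4
Reactants: 5 methyl 2-(3,5-dihydroxyphenyl)acetate
Product: 6 methyl 2-[3-(benzyloxy)-5-hydroxyphenyl]acetate
Conditions: BnBr (1 equiv), K2CO3 (1 equiv), acetone, reflux; chromatography, recovered 5 recycled
Reagents that add atoms: benzyl bromide, BrCc1ccccc1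
Why: Williamson etherification of one of two equivalent phenols; it is statistical, so 6 is separated from 5 and the dibenzyl ether, and K2CO3 is too weak to deprotonate the arylacetate methylene.

Step 5
Reactants: 6 methyl 2-[3-(benzyloxy)-5-hydroxyphenyl]acetate
Product: 7 methyl 2-[3-acetoxy-5-(benzyloxy)phenyl]acetate
Conditions: Ac2O, pyridine, rt
Reagents that add atoms: acetic anhydride, CC(=O)OC(C)=O
Why: O-acetylation; it turns the oxygen on the future D2 into a much weaker donor than the benzyloxy group on the future D4.

Step 6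
Reactants: 7 methyl 2-[3-acetoxy-5-(benzyloxy)phenyl]acetate
Product: 8 methyl 2-[3-acetoxy-5-(benzyloxy)-2-bromophenyl]acetate
Conditions: NBS (1.0 equiv), MeCN, 0 °C to rt, dark
Reagents that add atoms: N-bromosuccinimide, O=C1CCC(=O)N1Br
Why: Electrophilic aromatic bromination; the carbon para to the benzyloxy group and ortho to the acetoxy group (future D1) is the most activated, and ionic conditions leave the benzylic CH2 groups alone.

Step 7
Reactants: 8 methyl 2-[3-acetoxy-5-(benzyloxy)-2-bromophenyl]acetate
Product: 10 methyl 2-[5-(benzyloxy)-2-bromo-3-methoxyphenyl]acetate, via potassium phenoxide 9 (not isolated)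
Conditions: K2CO3, MeOH, rt; then MeI, DMF, rt
Reagents that add atoms: iodomethane, CI
Why: Methanolysis of the aryl acetate (the methyl ester is degenerate in methanol), then Williamson methylation of phenoxide 9 in the same flask; D2 now carries the methyl ether and D4 the benzyl ether.

Step 8
Reactants: 10 methyl 2-[5-(benzyloxy)-2-bromo-3-methoxyphenyl]acetate
Product: 11 2-[5-(benzyloxy)-2-bromo-3-methoxyphenyl]acetic acid
Conditions: LiOH, THF/H2O, rt; then 1 M HCl
Reagents that add atoms: lithium hydroxide, [Li+].[OH-]
Why: Saponification of the unhindered methyl ester; aryl bromide and ethers are inert.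

Step 9
Reactants: 11 2-[5-(benzyloxy)-2-bromo-3-methoxyphenyl]acetic acid
Product: 13 (4R)-4-benzyl-3-{2-[5-(benzyloxy)-2-bromo-3-methoxyphenyl]acetyl}oxazolidin-2-one, via mixed pivalic anhydride 12 (not isolated)
Conditions: PivCl, Et3N, THF, −20 °C; then (4R)-4-benzyloxazolidin-2-one, LiCl, rt
Reagents that add atoms: (4R)-4-benzyloxazolidin-2-one, O=C1N[C@H](Cc2ccccc2)CO1
Why: N-acylation of the auxiliary through the mixed anhydride with LiCl activation; it is mild enough to avoid ketene formation from the arylacetic acid.

Step 10
Reactants: 13 (4R)-4-benzyl-3-{2-[5-(benzyloxy)-2-bromo-3-methoxyphenyl]acetyl}oxazolidin-2-one; 4 4-(benzyloxy)-1-(bromomethyl)-2-(methoxymethoxy)benzene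
Product: 15 (4R)-4-benzyl-3-{(2R)-2-[5-(benzyloxy)-2-bromo-3-methoxyphenyl]-3-[4-(benzyloxy)-2-(methoxymethoxy)phenyl]propanoyl}oxazolidin-2-one, via sodium Z-enolate 14 (not isolated)
Conditions: NaN(SiMe3)2, THF, −78 °C; then 4, −78 to −40 °C; cold NH4Cl quench
Reagents that add atoms: none
Why: Evans asymmetric alkylation; the chelated Z-enolate is alkylated on the face away from the benzyl group of the (R)-auxiliary, which sets the future C3′ as (R), and the reactive benzylic bromide allows −78 °C, where the acidic α-aryl centre does not epimerise.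

Step 11
Reactants: 15 (4R)-4-benzyl-3-{(2R)-2-[5-(benzyloxy)-2-bromo-3-methoxyphenyl]-3-[4-(benzyloxy)-2-(methoxymethoxy)phenyl]propanoyl}oxazolidin-2-one
Product: 16 (2R)-2-[5-(benzyloxy)-2-bromo-3-methoxyphenyl]-3-[4-(benzyloxy)-2-(methoxymethoxy)phenyl]propan-1-ol
Conditions: LiBH4, THF, H2O (1 equiv), 0 °C
Reagents that add atoms: none
Why: Reductive cleavage of the imide, which is far more reactive than any other group present; the stereocentre is retained at 0 °C and the auxiliary is recovered.

Step 12
Reactants: 16 (2R)-2-[5-(benzyloxy)-2-bromo-3-methoxyphenyl]-3-[4-(benzyloxy)-2-(methoxymethoxy)phenyl]propan-1-ol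
Product: 17 5-(benzyloxy)-2-{(2R)-2-[5-(benzyloxy)-2-bromo-3-methoxyphenyl]-3-hydroxypropyl}phenol
Conditions: HCl (cat.), MeOH, 45 °C
Reagents that add atoms: none
Why: Acid-catalysed acetal exchange removes the methoxymethyl group; benzyl ethers, aryl bromide and the primary alcohol are stable.

Step 13
Reactants: 17 5-(benzyloxy)-2-{(2R)-2-[5-(benzyloxy)-2-bromo-3-methoxyphenyl]-3-hydroxypropyl}phenol
Product: 18 (3R)-7-(benzyloxy)-3-[5-(benzyloxy)-2-bromo-3-methoxyphenyl]chromane
Conditions: PPh3, DIAD, THF, 0 °C to rt
Reagents that add atoms: none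
Why: Intramolecular Mitsunobu etherification (6-exo-tet attack of the phenol on C2′) closes chroman 2; C3′ is not involved and keeps its configuration.

Step 14
Reactants: 18 (3R)-7-(benzyloxy)-3-[5-(benzyloxy)-2-bromo-3-methoxyphenyl]chromane; 1 4-(benzyloxy)-2-hydroxybenzaldehyde
Product: 21 5-(benzyloxy)-2-[ArD(hydroxy)methyl]phenol as both carbinol epimers, via aryllithium 19 (not isolated), via sodium phenoxide 20 (not isolated)
Conditions: 18, n-BuLi, THF, −78 °C; separately 1, NaH, THF, 0 °C; combine at −78 °C, warm to 0 °C; NH4Cl/pH 7 work-up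
Reagents that add atoms: none
Why: Bromine–lithium exchange, then addition of the aryllithium to the formyl group; pre-forming the phenoxide spares a second equivalent of 19, neutral work-up keeps the acid-labile carbinol, and its configuration is irrelevant because the carbon becomes trigonal in step 15.

Step 15
Reactants: 21 5-(benzyloxy)-2-[ArD(hydroxy)methyl]phenol; 22 3-{[tert-butyl(dimethyl)silyl]oxy}propanal
Product: 24 (3R,4S)-4-ArD-7-(benzyloxy)-3-({[tert-butyl(dimethyl)silyl]oxy}methyl)chroman-2-ol (3,4-trans; both C2 epimers), via ortho-quinone methide 23 (not isolated)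
Conditions: (R)-2-[diphenyl(trimethylsilyloxy)methyl]pyrrolidine (20 mol %), PhCO2H (20 mol %), 22 (3 equiv), CH2Cl2, 0 °C to rt
Reagents that add atoms: none
Why: Amine-catalysed formal [4+2] of an aldehyde with an ortho-quinone methide formed in situ (enamine Michael addition, 6-exo-trig aminal closure, hydrolysis); the E-enamine of 22 attacks the methide carbon with the face not shielded by the (R)-catalyst, which sets C3, and the compact transition state plus equilibration at the epimerisable C3 gives the 3,4-trans lactol, which sets C4, with no influence from C3′.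

Step 16
Reactants: 24 (3R,4S)-4-ArD-7-(benzyloxy)-3-({[tert-butyl(dimethyl)silyl]oxy}methyl)chroman-2-ol
Product: 25 (3S,4S)-4-ArD-7-(benzyloxy)-3-({[tert-butyl(dimethyl)silyl]oxy}methyl)chromane (3,4-trans)
Conditions: Et3SiH, BF3·OEt2, CH2Cl2, −78 to −30 °C
Reagents that add atoms: none
Why: Ionic hydrogenation of the lactol through the aryl oxocarbenium ion turns C2 into the methylene; C3 and C4 are untouched at low temperature, and partial loss of the silyl group would be harmless because step 17 removes it.

Step 17
Reactants: 25 (3S,4S)-4-ArD-7-(benzyloxy)-3-({[tert-butyl(dimethyl)silyl]oxy}methyl)chromane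
Product: 26 [(3R,4S)-4-ArD-7-(benzyloxy)chroman-3-yl]methanol
Conditions: HF·pyridine, THF/pyridine, 0 °C to rt
Reagents that add atoms: none
Why: Fluoride cleavage of the primary silyl ether; buffered HF leaves benzyl ethers and the electron-rich rings alone.

Step 18
Reactants: 26 [(3R,4S)-4-ArD-7-(benzyloxy)chroman-3-yl]methanol
Product: 27 (3S,4S)-4-ArD-7-(benzyloxy)chromane-3-carbaldehyde (3,4-trans)
Conditions: Dess–Martin periodinane, pyridine, CH2Cl2, 0 °C to rt; used directly
Reagents that add atoms: none
Why: Dess–Martin oxidation of the primary alcohol under buffered, non-epimerising conditions.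

Step 19
Reactants: 27 (3S,4S)-4-ArD-7-(benzyloxy)chromane-3-carbaldehyde
Product: 28 (3R,4S)-4-ArD-7-(benzyloxy)-3-ethynylchromane (3,4-trans)
Conditions: dimethyl (1-diazo-2-oxopropyl)phosphonate, K2CO3, MeOH/THF, 0 °C to rt
Reagents that add atoms: dimethyl (1-diazo-2-oxopropyl)phosphonate, COP(=O)(OC)C(=[N+]=[N-])C(C)=O
Why: Ohira–Bestmann variant of the Seyferth–Gilbert homologation (addition of the diazomethylphosphonate anion, loss of phosphate and N2 with 1,2-shift); homologation outruns enolisation, and trans is in any case the favoured arrangement at C3.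

Step 20
Reactants: 29 methyl vinyl ether; 30 chromium hexacarbonyl, Cr(CO)6
Product: 33 pentacarbonyl[methoxy(1-methoxyvinyl)carbene]chromium, via 1-methoxyvinyllithium 31 (not isolated), via lithium acylchromate 32 (not isolated)
Conditions: 29, t-BuLi, THF, −78 to 0 °C; Cr(CO)6, Et2O, 0 °C to rt; MeOTf, CH2Cl2, 0 °C; stored cold under argon
Reagents that add atoms: methyl trifluoromethanesulfonate, COS(=O)(=O)C(F)(F)F
Why: Fischer carbene synthesis (α-lithiation of the enol ether, addition to a carbonyl ligand, O-methylation of the acylate); the product is an α-substituted vinyl complex of zerovalent chromium of the isopropenyl type and so is not prone to polymerise.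

Step 21
Reactants: 28 (3R,4S)-4-ArD-7-(benzyloxy)-3-ethynylchromane; 33 pentacarbonyl[methoxy(1-methoxyvinyl)carbene]chromium
Product: 35 2-[(3R,4S)-4-ArD-7-(benzyloxy)chroman-3-yl]-4,5-dimethoxyphenol, via tricarbonylchromium arene complex 34 (not isolated)
Conditions: 33 (1.5 equiv), THF (0.05 M), 50 °C, argon; then air, EtOAc, silica, daylight, rt
Reagents that add atoms: none
Why: Thermal loss of one CO from 33 opens a coordination site; alkyne 28 binds and inserts into the Cr=C bond with its unsubstituted carbon bonding to the carbene carbon (B5–B6), giving a vinylcarbene in which the metal sits on the chromanyl-bearing carbon. CO insertion (B1–B2) then gives a chromium-bound dienylketene, whose 6π-electrocyclisation forms B2–B3 and closes the six-membered carbocycle ring B; tautomerisation gives the phenol as its Cr(CO)3 complex 34, and air oxidation releases 35. The closest known reaction type is the Dötz benzannulation of alkenyl(alkoxy)carbene complexes, including α-alkoxyalkenyl ones, with terminal alkynes to 4-alkoxyphenols. No stereocentre is formed, and C3, C4 and C3′ are spectators because the medium is neutral and the propargylic C3–H is never deprotonated. The selectivity needed is the regiochemistry of insertion; it is secured by the size difference between the secondary chromanyl substituent and hydrogen, which puts the larger group next to the carbonyl-derived carbon. Phenol formation is favoured over cyclopentannulation, furan or cyclobutenone formation by the alkenyl (not aryl) carbene, the coordinating solvent and the low concentration. Oxidative work-up is limited to air so that the hydroquinone monomethyl ether is not taken on to the quinone.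

Step 22
Reactants: 35 2-[(3R,4S)-4-ArD-7-(benzyloxy)chroman-3-yl]-4,5-dimethoxyphenol
Product: 36 (3R,4S)-3-(2-hydroxy-4,5-dimethoxyphenyl)-4-{4-hydroxy-2-[(3R)-7-hydroxychroman-3-yl]-6-methoxyphenyl}chroman-7-ol (CNP0266829.1)
Conditions: H2 (1 atm), Pd/C (10 %), EtOAc/MeOH, rt
Reagents that add atoms: none
Why: Hydrogenolysis of the three aryl benzyl ethers; O1–C2 and O1′–C2′ are alkyl aryl ethers on non-benzylic carbons and the C4–aryl bonds are not cleaved, so the three stereocentres are untouched.

## Compound list

1 | 4-(benzyloxy)-2-hydroxybenzaldehyde | O=Cc1ccc(OCc2ccccc2)cc1O | starting material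
2 | 4-(benzyloxy)-2-(methoxymethoxy)benzaldehyde | O=Cc1ccc(OCc2ccccc2)cc1OCOC | intermediate
3 | [4-(benzyloxy)-2-(methoxymethoxy)phenyl]methanol | OCc1ccc(OCc2ccccc2)cc1OCOC | intermediate
4 | 4-(benzyloxy)-1-(bromomethyl)-2-(methoxymethoxy)benzene | BrCc1ccc(OCc2ccccc2)cc1OCOC | intermediate
5 | methyl 2-(3,5-dihydroxyphenyl)acetate | COC(=O)Cc1cc(O)cc(O)c1 | starting material
6 | methyl 2-[3-(benzyloxy)-5-hydroxyphenyl]acetate | COC(=O)Cc1cc(O)cc(OCc2ccccc2)c1 | intermediate
7 | methyl 2-[3-acetoxy-5-(benzyloxy)phenyl]acetate | COC(=O)Cc1cc(OC(C)=O)cc(OCc2ccccc2)c1 | intermediate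
8 | methyl 2-[3-acetoxy-5-(benzyloxy)-2-bromophenyl]acetate | COC(=O)Cc1cc(OCc2ccccc2)cc(OC(C)=O)c1Br | intermediate
9 | potassium 5-(benzyloxy)-2-bromo-3-(2-methoxy-2-oxoethyl)phenoxide | [K+].[O-]c1cc(OCc2ccccc2)cc(CC(=O)OC)c1Br | intermediate
10 | methyl 2-[5-(benzyloxy)-2-bromo-3-methoxyphenyl]acetate | COC(=O)Cc1cc(OCc2ccccc2)cc(OC)c1Br | intermediate
11 | 2-[5-(benzyloxy)-2-bromo-3-methoxyphenyl]acetic acid | OC(=O)Cc1cc(OCc2ccccc2)cc(OC)c1Br | intermediate
12 | mixed anhydride of 11 with pivalic acid | CC(C)(C)C(=O)OC(=O)Cc1cc(OCc2ccccc2)cc(OC)c1Br | intermediate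
13 | (4R)-4-benzyl-3-{2-[5-(benzyloxy)-2-bromo-3-methoxyphenyl]acetyl}oxazolidin-2-one | O=C(Cc1cc(OCc2ccccc2)cc(OC)c1Br)N1[C@H](Cc2ccccc2)COC1=O | intermediate
14 | sodium (Z)-enolate of 13 | [Na+].[O-]/C(=C\c1cc(OCc2ccccc2)cc(OC)c1Br)N1[C@H](Cc2ccccc2)COC1=O | intermediate
15 | (4R)-4-benzyl-3-{(2R)-2-[5-(benzyloxy)-2-bromo-3-methoxyphenyl]-3-[4-(benzyloxy)-2-(methoxymethoxy)phenyl]propanoyl}oxazolidin-2-one | COc1cc(OCc2ccccc2)cc([C@@H](Cc2ccc(OCc3ccccc3)cc2OCOC)C(=O)N2[C@H](Cc3ccccc3)COC2=O)c1Br | intermediate
16 | (2R)-2-[5-(benzyloxy)-2-bromo-3-methoxyphenyl]-3-[4-(benzyloxy)-2-(methoxymethoxy)phenyl]propan-1-ol | COc1cc(OCc2ccccc2)cc([C@@H](Cc2ccc(OCc3ccccc3)cc2OCOC)CO)c1Br | intermediate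
17 | 5-(benzyloxy)-2-{(2R)-2-[5-(benzyloxy)-2-bromo-3-methoxyphenyl]-3-hydroxypropyl}phenol | COc1cc(OCc2ccccc2)cc([C@@H](Cc2ccc(OCc3ccccc3)cc2O)CO)c1Br | intermediate
18 | (3R)-7-(benzyloxy)-3-[5-(benzyloxy)-2-bromo-3-methoxyphenyl]chromane | COc1cc(OCc2ccccc2)cc([C@@H]2COc3cc(OCc4ccccc4)ccc3C2)c1Br | intermediate
19 | ArD–lithium, {4-(benzyloxy)-2-[(3R)-7-(benzyloxy)chroman-3-yl]-6-methoxyphenyl}lithium | COc1cc(OCc2ccccc2)cc([C@@H]2COc3cc(OCc4ccccc4)ccc3C2)c1[Li] | intermediate
20 | sodium 5-(benzyloxy)-2-formylphenoxide | [Na+].[O-]c1cc(OCc2ccccc2)ccc1C=O | intermediate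
21 | 5-(benzyloxy)-2-[ArD(hydroxy)methyl]phenol (both carbinol epimers) | COc1cc(OCc2ccccc2)cc([C@@H]2COc3cc(OCc4ccccc4)ccc3C2)c1C(O)c1ccc(OCc2ccccc2)cc1O | intermediate
22 | 3-{[tert-butyl(dimethyl)silyl]oxy}propanal | O=CCCO[Si](C)(C)C(C)(C)C | starting material
23 | 3-(benzyloxy)-6-(ArD-methylidene)cyclohexa-2,4-dien-1-one (ortho-quinone methide) | COc1cc(OCc2ccccc2)cc([C@@H]2COc3cc(OCc4ccccc4)ccc3C2)c1C=C1C=CC(OCc2ccccc2)=CC1=O | intermediate
24 | (3R,4S)-4-ArD-7-(benzyloxy)-3-({[tert-butyl(dimethyl)silyl]oxy}methyl)chroman-2-ol (3,4-trans, C2 epimers) | CC(C)(C)[Si](C)(C)OC[C@@H]2C(O)Oc3cc(OCc4ccccc4)ccc3[C@H]2c2c(OC)cc(OCc4ccccc4)cc2[C@@H]2COc3cc(OCc4ccccc4)ccc3C2 | intermediate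
25 | (3S,4S)-4-ArD-7-(benzyloxy)-3-({[tert-butyl(dimethyl)silyl]oxy}methyl)chromane (3,4-trans) | CC(C)(C)[Si](C)(C)OC[C@@H]2COc3cc(OCc4ccccc4)ccc3[C@H]2c2c(OC)cc(OCc4ccccc4)cc2[C@@H]2COc3cc(OCc4ccccc4)ccc3C2 | intermediate
26 | [(3R,4S)-4-ArD-7-(benzyloxy)chroman-3-yl]methanol (3,4-trans) | OC[C@@H]2COc3cc(OCc4ccccc4)ccc3[C@H]2c2c(OC)cc(OCc4ccccc4)cc2[C@@H]2COc3cc(OCc4ccccc4)ccc3C2 | intermediate
27 | (3S,4S)-4-ArD-7-(benzyloxy)chromane-3-carbaldehyde (3,4-trans) | O=C[C@@H]2COc3cc(OCc4ccccc4)ccc3[C@H]2c2c(OC)cc(OCc4ccccc4)cc2[C@@H]2COc3cc(OCc4ccccc4)ccc3C2 | intermediate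
28 | (3R,4S)-4-ArD-7-(benzyloxy)-3-ethynylchromane (3,4-trans) | C#C[C@@H]2COc3cc(OCc4ccccc4)ccc3[C@H]2c2c(OC)cc(OCc4ccccc4)cc2[C@@H]2COc3cc(OCc4ccccc4)ccc3C2 | intermediate
29 | methyl vinyl ether | COC=C | starting material
30 | chromium hexacarbonyl, Cr(CO)6 | O=C=[Cr](=C=O)(=C=O)(=C=O)(=C=O)=C=O | starting material
31 | 1-methoxyvinyllithium | [Li]C(=C)OC | intermediate
32 | lithium pentacarbonyl(2-methoxyacryloyl)chromate | COC(=C)C(O[Li])=[Cr](=C=O)(=C=O)(=C=O)(=C=O)=C=O | intermediate
33 | pentacarbonyl[methoxy(1-methoxyvinyl)carbene]chromium | COC(=C)C(OC)=[Cr](=C=O)(=C=O)(=C=O)(=C=O)=C=O | intermediate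
34 | tricarbonyl(η6-ring B)chromium complex of 35 | COc1cc(O)c([C@@H]2COc3cc(OCc4ccccc4)ccc3[C@H]2c2c(OC)cc(OCc4ccccc4)cc2[C@@H]2COc3cc(OCc4ccccc4)ccc3C2)cc1OC.O=C=[Cr](=C=O)=C=O | intermediate
35 | 2-[(3R,4S)-4-ArD-7-(benzyloxy)chroman-3-yl]-4,5-dimethoxyphenol | COc1cc(O)c([C@@H]2COc3cc(OCc4ccccc4)ccc3[C@H]2c2c(OC)cc(OCc4ccccc4)cc2[C@@H]2COc3cc(OCc4ccccc4)ccc3C2)cc1OC | intermediate
36 | (3R,4S)-3-(2-hydroxy-4,5-dimethoxyphenyl)-4-{4-hydroxy-2-[(3R)-7-hydroxychroman-3-yl]-6-methoxyphenyl}chroman-7-ol | COc1cc(O)c([C@@H]2COc3cc(O)ccc3[C@H]2c2c(OC)cc(O)cc2[C@@H]2COc3cc(O)ccc3C2)cc1OC | target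

## Step count and least certain steps

Total step count: 22. Longest linear sequence: 18 steps (from 5 through steps 4 to 19, then 21 and 22).

**Step 21 (key step).**
- Risk: the vinylcarbene formed after alkyne insertion may be diverted before or after CO insertion (cyclopentannulation, furan or cyclobutenone formation). The terminal alkyne may oligomerise on the metal. The electron-rich, thermally labile carbene complex may decompose faster than it loses CO and binds the α-branched alkyne. Over-oxidation of the hydroquinone monoether during decomplexation is a further loss channel.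
- Fallback: ring B is brought in ready-made by a C(sp3)–C(sp2) coupling, setting out from aldehyde 27. Pinnick oxidation (NaClO2, NaH2PO4, 2-methyl-2-butene) gives the chroman-3-carboxylic acid F1, which is converted with N-hydroxyphthalimide and N,N′-diisopropylcarbodiimide into the redox-active ester F2. Commercial 2-bromo-4,5-dimethoxyphenol is O-benzylated to 1-(benzyloxy)-2-bromo-4,5-dimethoxybenzene F3, and n-BuLi followed by ZnCl2 gives the arylzinc chloride F4. Decarboxylative Negishi arylation of F2 with F4 (NiCl2·glyme, 4,4′-di-tert-butyl-2,2′-bipyridine, THF/DMF) should give the tetrabenzyl ether F5, the C3 radical being captured trans to ring D. Hydrogenolysis under the conditions of step 22 brings the fallback back to the route at 36.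

**Step 15.**
- Risk: the bulky catalyst-bound enamine may add only sluggishly to the methide carbon, which is screened on both faces by the ortho substituents of ring D. Methide 23 would then be lost to oligomerisation, or facial selectivity would erode.
- Fallback: catalyst control is given up in favour of a small, more nucleophilic achiral enamine. Starting from 21, the preformed pyrrolidine enamine F6 of 22 is added with a trace of acid. Hydrolysis should give both trans lactols, 24 and the lactol F7 with inverted C3 and C4. Because C3′ is fixed, these are diastereomers and are separated by chromatography; the route is rejoined at 24.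

**Step 14.**
- Risk: addition may be incomplete because phenoxide 20 is a deactivated, poorly soluble electrophile and the flanked aryllithium 19 is slow, so that 19 is protonated instead. The carbinol may also ionise on work-up.
- Fallback: starting from 18, aryllithium 19 is added to the O-Boc aldehyde F8 (from 1 and Boc2O). The carbonate then migrates from the phenol oxygen to the new alkoxide, and a cold acetic acid quench gives the phenolic benzylic carbonate F9. F9 releases methide 23 with mild base (NaHCO3) and enters step 15 in place of 21, rejoining the route at 24.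

**Step 16.**
- Risk: the oxocarbenium ion may lose the C3 proton to a 4H-chromene enol ether and be reprotonated, epimerising C3. Lewis acid may also cause cleavage at the doubly activated C4.
- Fallback: no cationic intermediate. Starting from 24, NaBH4 reduces the open hydroxy-aldehyde form to the phenol–primary alcohol F10, and Mitsunobu etherification as in step 13 closes the ring to 25.

**Step 19.**
- Risk: aldehyde 27 may enolise in carbonate/methanol before it is homologated, followed by β-elimination of the ring A phenoxide (retro-oxa-Michael ring opening) or epimerisation at C3.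
- Fallback: Corey–Fuchs sequence. Starting from 27, CBr4/PPh3 with Et3N gives the 1,1-dibromoalkene F11 without base-mediated enolisation; n-BuLi (2 equiv, THF, −78 °C) then gives alkyne 28 after rearrangement of the carbenoid and protonation.

## Further compounds

F1 | step 21 | (3S,4S)-4-ArD-7-(benzyloxy)chromane-3-carboxylic acid | OC(=O)[C@@H]2COc3cc(OCc4ccccc4)ccc3[C@H]2c2c(OC)cc(OCc4ccccc4)cc2[C@@H]2COc3cc(OCc4ccccc4)ccc3C2
F2 | step 21 | 1,3-dioxoisoindolin-2-yl (3S,4S)-4-ArD-7-(benzyloxy)chromane-3-carboxylate | O=C(ON1C(=O)c5ccccc5C1=O)[C@@H]2COc3cc(OCc4ccccc4)ccc3[C@H]2c2c(OC)cc(OCc4ccccc4)cc2[C@@H]2COc3cc(OCc4ccccc4)ccc3C2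
F3 | step 21 | 1-(benzyloxy)-2-bromo-4,5-dimethoxybenzene | COc1cc(Br)c(OCc2ccccc2)cc1OC
F4 | step 21 | [2-(benzyloxy)-4,5-dimethoxyphenyl]zinc chloride | COc1cc([Zn]Cl)c(OCc2ccccc2)cc1OC
F5 | step 21 | (3R,4S)-4-ArD-7-(benzyloxy)-3-[2-(benzyloxy)-4,5-dimethoxyphenyl]chromane | COc1cc(OCc4ccccc4)c([C@@H]2COc3cc(OCc4ccccc4)ccc3[C@H]2c2c(OC)cc(OCc4ccccc4)cc2[C@@H]2COc3cc(OCc4ccccc4)ccc3C2)cc1OC
F6 | step 15 | 1-[(E)-3-{[tert-butyl(dimethyl)silyl]oxy}prop-1-en-1-yl]pyrrolidine | CC(C)(C)[Si](C)(C)OC/C=C/N1CCCC1
F7 | step 15 | (3S,4R)-4-ArD-7-(benzyloxy)-3-({[tert-butyl(dimethyl)silyl]oxy}methyl)chroman-2-ol (diastereomer of 24) | CC(C)(C)[Si](C)(C)OC[C@H]2C(O)Oc3cc(OCc4ccccc4)ccc3[C@@H]2c2c(OC)cc(OCc4ccccc4)cc2[C@@H]2COc3cc(OCc4ccccc4)ccc3C2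
F8 | step 14 | 5-(benzyloxy)-2-formylphenyl tert-butyl carbonate | O=Cc1ccc(OCc2ccccc2)cc1OC(=O)OC(C)(C)C
F9 | step 14 | ArD[4-(benzyloxy)-2-hydroxyphenyl]methyl tert-butyl carbonate | COc1cc(OCc2ccccc2)cc([C@@H]2COc3cc(OCc4ccccc4)ccc3C2)c1C(OC(=O)OC(C)(C)C)c1ccc(OCc2ccccc2)cc1O
F10 | step 16 | 5-(benzyloxy)-2-[(1S,2S)-1-ArD-3-{[tert-butyl(dimethyl)silyl]oxy}-2-(hydroxymethyl)propyl]phenol | CC(C)(C)[Si](C)(C)OC[C@H](CO)[C@@H](c1ccc(OCc2ccccc2)cc1O)c1c(OC)cc(OCc2ccccc2)cc1[C@@H]1COc2cc(OCc3ccccc3)ccc2C1
F11 | step 19 | (3R,4S)-4-ArD-7-(benzyloxy)-3-(2,2-dibromoethenyl)chromane | BrC(Br)=C[C@@H]2COc3cc(OCc4ccccc4)ccc3[C@H]2c2c(OC)cc(OCc4ccccc4)cc2[C@@H]2COc3cc(OCc4ccccc4)ccc3C2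
A1 | alternative 1 | 5-(benzyloxy)-3-methoxy-2-(trimethylsilyl)phenyl trifluoromethanesulfonate | COc1cc(OCc2ccccc2)cc(OS(=O)(=O)C(F)(F)F)c1[Si](C)(C)C
A2 | alternative 1 | methyl 3-[4-(benzyloxy)-2-(methoxymethoxy)phenyl]-3-oxopropanoate | COC(=O)CC(=O)c1ccc(OCc2ccccc2)cc1OCOC
A3 | alternative 1 | methyl 2-{5-(benzyloxy)-2-[4-(benzyloxy)-2-(methoxymethoxy)benzoyl]-3-methoxyphenyl}acetate | COC(=O)Cc1cc(OCc2ccccc2)cc(OC)c1C(=O)c1ccc(OCc2ccccc2)cc1OCOC
A4 | alternative 2 | 4-nitrophenyl 2-[2-(benzyloxy)-4,5-dimethoxyphenyl]acetate | COc1cc(OCc2ccccc2)c(CC(=O)Oc2ccc(cc2)[N+](=O)[O-])cc1OC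
A5 | alternative 2 | trans-4-ArD-7-(benzyloxy)-3-[2-(benzyloxy)-4,5-dimethoxyphenyl]chroman-2-one | COc1cc(OCc4ccccc4)c([C@@H]2C(=O)Oc3cc(OCc4ccccc4)ccc3[C@H]2c2c(OC)cc(OCc4ccccc4)cc2[C@@H]2COc3cc(OCc4ccccc4)ccc3C2)cc1OC
A6 | alternative 3 | 1-[4-(benzyloxy)-2-(methoxymethoxy)phenyl]-3-[(3R)-7-(benzyloxy)chroman-3-yl]prop-2-yn-1-one | COCOc1cc(OCc2ccccc2)ccc1C(=O)C#C[C@@H]1COc2cc(OCc3ccccc3)ccc2C1
A7 | alternative 3 | 1,1-dimethoxy-3-(trimethylsilyloxy)buta-1,3-diene | COC(OC)=CC(=C)O[Si](C)(C)C
A8 | alternative 3 | [4-(benzyloxy)-2-(methoxymethoxy)phenyl]{2-[(3R)-7-(benzyloxy)chroman-3-yl]-4-hydroxy-6-methoxyphenyl}methanone | COCOc1cc(OCc2ccccc2)ccc1C(=O)c1c(OC)cc(O)cc1[C@@H]1COc2cc(OCc3ccccc3)ccc2C1
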